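Retrosynthesis: the acetate, dioxolane and tosyl masks are removed first. N1–C2 and C3–CH2 of indole A are then cut together, with the side chain taken back to an acetic ester. The aryl–alkyne bond follows, and last the C1′–C3 bond to indole B, which leads to a C5 epoxy alcohol.
Enabling feature: on the pyrrole ring of indole A the C1′ methine sits on C2 and the CH2 of the oxygenated two-carbon chain on the adjacent C3. C2 and C3 therefore map onto the two carbons of an alkyne held ortho to an anilide nitrogen, across which N and CH2 can be added.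
Forward order: C5 enynol, epoxy alcohol, indole B joined at C1′, diol tied up as a dioxolane, benzene ring of indole A joined by Sonogashira coupling, pyrrole ring of indole A closed together with its side chain. Reduction, detosylation, acetylation and acetal hydrolysis finish the route.
Stereochemistry: C2′ comes from a Sharpless asymmetric epoxidation of the E-enynol with a D-(−)-tartrate. C1′ comes from invertive opening of the trans-oxirane at its propargylic carbon. Neither centre is touched afterwards.

Key step: step 9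

Assumption: (E)-pent-2-en-4-yn-1-ol is used geometrically pure (an E/Z mixture would be fractionated first), because the alkene geometry becomes the C1′/C2′ relative configuration.
Remark: the descriptor at C1′ reads S, R, R and S again along the route (alkyne capped by Si, by H, by aryl, then indole A), and that at C2′ changes from R to S on oxirane opening. These are changes of CIP priority only; the geometry is fixed after step 3.

Step 1
Reactants: 1 (E)-pent-2-en-4-yn-1-ol
Product: 3 (E)-5-(trimethylsilyl)pent-2-en-4-yn-1-ol, via bis-silylated enynol 2 (not isolated)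
Conditions: n-BuLi (2.1 equiv), THF, −78 °C; TMSCl (2.2 equiv), −78 °C to rt; 1 M HCl, rt
Reagents that add atoms: chlorotrimethylsilane, C[Si](C)(C)Cl
Why: Double deprotonation and C,O-bis-silylation followed by selective acid hydrolysis of the far more labile O–Si bond is the standard silylation of a terminal alkynol, and it leaves the E alkene untouched.

Step 2
Reactants: 3 (E)-5-(trimethylsilyl)pent-2-en-4-yn-1-ol
Product: 4 [(2R,3R)-3-[(trimethylsilyl)ethynyl]oxiran-2-yl]methanol
Conditions: Ti(OiPr)4 (0.2 equiv), D-(−)-DIPT (0.24 equiv), t-BuOOH (2 equiv, in decane), 4 Å MS, CH2Cl2, −20 °C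
Reagents that add atoms: tert-butyl hydroperoxide, CC(C)(C)OO
Why: In this Sharpless asymmetric epoxidation the allylic hydroxyl binds the titanium tartrate peroxo complex, which with the D-(−)-tartrate delivers oxygen to the alkene face that gives the (2R,3R)-trans-oxirane, so both centres arise under reagent control while the alkyne stays inert.

Step 3
Reactants: 4 [(2R,3R)-3-[(trimethylsilyl)ethynyl]oxiran-2-yl]methanol; 5 1H-indole
Product: 6 (2S,3S)-3-(1H-indol-3-yl)-5-(trimethylsilyl)pent-4-yne-1,2-diol
Conditions: 5 (2 equiv), Sc(OTf)3 (10 mol %), CH2Cl2, −20 °C to rt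
Reagents that add atoms: none
Why: Proposed new method: Sc(OTf)3 binds the oxirane oxygen and the neighbouring hydroxyl as a chelate, which selectively weakens the C3–O bond (C3 is propargylic, C2 is deactivated by the CH2OH group), and neutral indole attacks C3 through its own C3 from the face opposite the departing oxygen in a borderline SN2 Friedel–Crafts alkylation, so that C1′ is set by inversion and C2′ keeps its C–O bond, while the Me3Si cap blocks SN2′ attack at the alkyne terminus; the closest known reaction type is the Lewis-acid-catalysed, invertive opening of aryl oxiranes by indoles at the benzylic carbon, transferred here from a benzylic to a propargylic oxirane carbon.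

Step 4
Reactants: 6 (2S,3S)-3-(1H-indol-3-yl)-5-(trimethylsilyl)pent-4-yne-1,2-diol
Product: 7 3-[(1S)-1-[(4S)-2,2-dimethyl-1,3-dioxolan-4-yl]-3-(trimethylsilyl)prop-2-yn-1-yl]-1H-indole
Conditions: Me2C(OMe)2, PPTS (cat.), CH2Cl2, rt
Reagents that add atoms: 2,2-dimethoxypropane, COC(C)(C)OC
Why: Acid-catalysed transacetalisation of a terminal 1,2-diol to the five-membered dioxolane is routine, breaks no bond at a stereocentre, and uses an acid too weak to harm the indole or the C–Si bond.

Step 5
Reactants: 7 3-[(1S)-1-[(4S)-2,2-dimethyl-1,3-dioxolan-4-yl]-3-(trimethylsilyl)prop-2-yn-1-yl]-1H-indole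
Product: 8 3-[(1S)-1-[(4S)-2,2-dimethyl-1,3-dioxolan-4-yl]-3-(trimethylsilyl)prop-2-yn-1-yl]-1-tosyl-1H-indole
Conditions: NaH (1.05 equiv), DMF, 0 °C; TsCl, 0 °C to rt
Reagents that add atoms: p-toluenesulfonyl chloride, Cc1ccc(cc1)S(=O)(=O)Cl
Why: The indole N–H is by far the most acidic site, so one equivalent of NaH gives only the indolide, which is sulfonylated at nitrogen in a standard N-tosylation that keeps strong base away from the C1′–H.

Step 6
Reactants: 8 3-[(1S)-1-[(4S)-2,2-dimethyl-1,3-dioxolan-4-yl]-3-(trimethylsilyl)prop-2-yn-1-yl]-1-tosyl-1H-indole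
Product: 9 3-[(1R)-1-[(4S)-2,2-dimethyl-1,3-dioxolan-4-yl]prop-2-yn-1-yl]-1-tosyl-1H-indole
Conditions: TBAF, AcOH (1:1), THF, 0 °C
Reagents that add atoms: none
Why: Fluoride-induced protodesilylation of an alkynylsilane is fast at 0 °C, and the acetic acid buffer keeps the medium from becoming basic enough to isomerise the propargylic C1′–H to an allene or to attack the sulfonamide.

Step 7
Reactants: 10 2-iodoaniline
Product: 11 2,2,2-trifluoro-N-(2-iodophenyl)acetamide
Conditions: (CF3CO)2O, CH2Cl2, 0 °C to rt
Reagents that add atoms: trifluoroacetic anhydride, O=C(OC(=O)C(F)(F)F)C(F)(F)F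
Why: N-Acylation of an aniline by this highly electrophilic anhydride is routine and installs the acidic N–H that a carbonate base can later deprotonate.

Step 8
Reactants: 9 3-[(1R)-1-[(4S)-2,2-dimethyl-1,3-dioxolan-4-yl]prop-2-yn-1-yl]-1-tosyl-1H-indole; 11 2,2,2-trifluoro-N-(2-iodophenyl)acetamide
Product: 12 N-[2-[(3R)-3-[(4S)-2,2-dimethyl-1,3-dioxolan-4-yl]-3-(1-tosyl-1H-indol-3-yl)prop-1-yn-1-yl]phenyl]-2,2,2-trifluoroacetamide
Conditions: PdCl2(PPh3)2 (3 mol %), CuI (5 mol %), Et3N, DMF, rt
Reagents that add atoms: none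
Why: Sonogashira coupling of an aryl iodide with a terminal alkyne runs at room temperature, where the coupled 2-alkynyltrifluoroacetanilide does not yet cyclise and the amine base is too weak to disturb C1′.

Step 9
Reactants: 12 N-[2-[(3R)-3-[(4S)-2,2-dimethyl-1,3-dioxolan-4-yl]-3-(1-tosyl-1H-indol-3-yl)prop-1-yn-1-yl]phenyl]-2,2,2-trifluoroacetamide; 13 ethyl iodoacetate
Product: 15 ethyl 2-[2-[(S)-[(4S)-2,2-dimethyl-1,3-dioxolan-4-yl](1-tosyl-1H-indol-3-yl)methyl]-1H-indol-3-yl]acetate, via N-trifluoroacetylindole 14 (not isolated)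
Conditions: Pd(PPh3)4 (5 mol %), anhydrous K2CO3 (3 equiv), 13 (2 equiv, slow addition), THF, 60 °C; then H2O, rt
Reagents that add atoms: none
Why: Oxidative addition of the C–I bond of 13 to zerovalent palladium gives an (ethoxycarbonylmethyl)palladium iodide, a divalent palladium π-acid that coordinates the alkyne of 12, whose acidic CF3CONH group is deprotonated by K2CO3. The nitrogen anion adds anti to the metal at the alkyne carbon that carries C1′, a 5-endo-dig closure that forms N1–C2 and the pyrrole ring of indole A and leaves palladium on the future C3; C–C reductive elimination then forms C3–CH2 and returns zerovalent palladium, and water with carbonate strips the labile N-trifluoroacetyl group of 14. The closest known reaction type is the aminopalladation–reductive elimination indole synthesis from 2-alkynyltrifluoroacetanilides, established for aryl, vinyl, allyl and benzyl electrophiles and extended to α-iodo esters, which carry no β-hydrogen next to the palladium-bound carbon. No stereocentre is created; C1′ and C2′ are spectators that meet only a weak, insoluble base and no acid, so the dioxolane and the doubly activated C1′–H should be left alone. Regiochemistry is fixed by the ortho tether, since nitrogen can reach only the distal alkyne carbon, so C1′ must end on C2 and the ester chain on C3. The chemoselectivity needed is carbon transfer through palladium ahead of direct N-alkylation of the anilide and of electrophile-free cycloisomerisation to the C3–H indole: slow addition leaves 13 to the fast oxidative addition, the dry medium withholds protons from the indol-3-ylpalladium species, and the tosyl group on indole B shuts off its nitrogen and its C2=C3 π-bond as competing nucleophiles.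

Step 10
Reactants: 15 ethyl 2-[2-[(S)-[(4S)-2,2-dimethyl-1,3-dioxolan-4-yl](1-tosyl-1H-indol-3-yl)methyl]-1H-indol-3-yl]acetate
Product: 16 2-[2-[(S)-[(4S)-2,2-dimethyl-1,3-dioxolan-4-yl](1-tosyl-1H-indol-3-yl)methyl]-1H-indol-3-yl]ethan-1-ol
Conditions: LiBH4, THF, 0 to 40 °C
Reagents that add atoms: none
Why: LiBH4 reduces the ester to the primary alcohol chemoselectively and leaves the sulfonamide, the dioxolane and both indole rings untouched.

Step 11
Reactants: 16 2-[2-[(S)-[(4S)-2,2-dimethyl-1,3-dioxolan-4-yl](1-tosyl-1H-indol-3-yl)methyl]-1H-indol-3-yl]ethan-1-ol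
Product: 17 2-[2-[(S)-[(4S)-2,2-dimethyl-1,3-dioxolan-4-yl](1H-indol-3-yl)methyl]-1H-indol-3-yl]ethan-1-ol
Conditions: Mg turnings, MeOH, rt, sonication
Reagents that add atoms: none
Why: Single-electron reduction by magnesium in methanol cleaves the N–S bond of N-sulfonylindoles (reductive desulfonylation) without touching acetal or alcohol, and it is placed before the acetylation because the methoxide formed would transesterify an acetate.

Step 12
Reactants: 17 2-[2-[(S)-[(4S)-2,2-dimethyl-1,3-dioxolan-4-yl](1H-indol-3-yl)methyl]-1H-indol-3-yl]ethan-1-ol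
Product: 18 2-[2-[(S)-[(4S)-2,2-dimethyl-1,3-dioxolan-4-yl](1H-indol-3-yl)methyl]-1H-indol-3-yl]ethyl acetate
Conditions: Ac2O (1.2 equiv), pyridine, CH2Cl2, 0 °C to rt
Reagents that add atoms: acetic anhydride, CC(=O)OC(C)=O
Why: With the diol masked, the primary alcohol is the only competent nucleophile, since indole N–H is not acylated by Ac2O and pyridine without an acyl-transfer catalyst or a strong base.

Step 13
Reactants: 18 2-[2-[(S)-[(4S)-2,2-dimethyl-1,3-dioxolan-4-yl](1H-indol-3-yl)methyl]-1H-indol-3-yl]ethyl acetate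
Product: 19 colletotryptin C, 2-[2-[(1S,2S)-2,3-dihydroxy-1-(1H-indol-3-yl)propyl]-1H-indol-3-yl]ethyl acetate
Conditions: AcOH/H2O (4:1), 40 °C
Reagents that add atoms: none
Why: Aqueous acetic acid hydrolyses a terminal isopropylidene acetal at the acetal carbon, so the C2′–O bond and its configuration persist, and the medium is mild enough for the primary acetate and the bis-indolyl methine to survive.

Compound list
1 | (E)-pent-2-en-4-yn-1-ol | OC/C=C/C#C | starting material
2 | trimethyl{[(E)-5-(trimethylsilyl)pent-2-en-4-yn-1-yl]oxy}silane | C[Si](C)(C)OC/C=C/C#C[Si](C)(C)C | intermediate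
3 | (E)-5-(trimethylsilyl)pent-2-en-4-yn-1-ol | OC/C=C/C#C[Si](C)(C)C | intermediate
4 | [(2R,3R)-3-[(trimethylsilyl)ethynyl]oxiran-2-yl]methanol | OC[C@H]1O[C@@H]1C#C[Si](C)(C)C | intermediate
5 | 1H-indole | c1ccc2[nH]ccc2c1 | starting material
6 | (2S,3S)-3-(1H-indol-3-yl)-5-(trimethylsilyl)pent-4-yne-1,2-diol | C[Si](C)(C)C#C[C@H](c1c[nH]c2ccccc12)[C@H](O)CO | intermediate
7 | 3-[(1S)-1-[(4S)-2,2-dimethyl-1,3-dioxolan-4-yl]-3-(trimethylsilyl)prop-2-yn-1-yl]-1H-indole | C[Si](C)(C)C#C[C@H](c1c[nH]c2ccccc12)[C@H]1COC(C)(C)O1 | intermediate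
8 | 3-[(1S)-1-[(4S)-2,2-dimethyl-1,3-dioxolan-4-yl]-3-(trimethylsilyl)prop-2-yn-1-yl]-1-tosyl-1H-indole | C[Si](C)(C)C#C[C@H](c1cn(S(=O)(=O)c2ccc(C)cc2)c2ccccc12)[C@H]1COC(C)(C)O1 | intermediate
9 | 3-[(1R)-1-[(4S)-2,2-dimethyl-1,3-dioxolan-4-yl]prop-2-yn-1-yl]-1-tosyl-1H-indole | C#C[C@H](c1cn(S(=O)(=O)c2ccc(C)cc2)c2ccccc12)[C@H]1COC(C)(C)O1 | intermediate
10 | 2-iodoaniline | Nc1ccccc1I | starting material
11 | 2,2,2-trifluoro-N-(2-iodophenyl)acetamide | FC(F)(F)C(=O)Nc1ccccc1I | intermediate
12 | N-[2-[(3R)-3-[(4S)-2,2-dimethyl-1,3-dioxolan-4-yl]-3-(1-tosyl-1H-indol-3-yl)prop-1-yn-1-yl]phenyl]-2,2,2-trifluoroacetamide | FC(F)(F)C(=O)Nc1ccccc1C#C[C@H](c1cn(S(=O)(=O)c2ccc(C)cc2)c2ccccc12)[C@H]1COC(C)(C)O1 | intermediate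
13 | ethyl iodoacetate | CCOC(=O)CI | starting material
14 | ethyl 2-[2-[(S)-[(4S)-2,2-dimethyl-1,3-dioxolan-4-yl](1-tosyl-1H-indol-3-yl)methyl]-1-(trifluoroacetyl)-1H-indol-3-yl]acetate | CCOC(=O)Cc1c([C@H](c2cn(S(=O)(=O)c3ccc(C)cc3)c3ccccc23)[C@H]2COC(C)(C)O2)n(C(=O)C(F)(F)F)c2ccccc12 | intermediate
15 | ethyl 2-[2-[(S)-[(4S)-2,2-dimethyl-1,3-dioxolan-4-yl](1-tosyl-1H-indol-3-yl)methyl]-1H-indol-3-yl]acetate | CCOC(=O)Cc1c([C@H](c2cn(S(=O)(=O)c3ccc(C)cc3)c3ccccc23)[C@H]2COC(C)(C)O2)[nH]c2ccccc12 | intermediate
16 | 2-[2-[(S)-[(4S)-2,2-dimethyl-1,3-dioxolan-4-yl](1-tosyl-1H-indol-3-yl)methyl]-1H-indol-3-yl]ethan-1-ol | OCCc1c([C@H](c2cn(S(=O)(=O)c3ccc(C)cc3)c3ccccc23)[C@H]2COC(C)(C)O2)[nH]c2ccccc12 | intermediate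
17 | 2-[2-[(S)-[(4S)-2,2-dimethyl-1,3-dioxolan-4-yl](1H-indol-3-yl)methyl]-1H-indol-3-yl]ethan-1-ol | OCCc1c([C@H](c2c[nH]c3ccccc23)[C@H]2COC(C)(C)O2)[nH]c2ccccc12 | intermediate
18 | 2-[2-[(S)-[(4S)-2,2-dimethyl-1,3-dioxolan-4-yl](1H-indol-3-yl)methyl]-1H-indol-3-yl]ethyl acetate | CC(=O)OCCc1c([C@H](c2c[nH]c3ccccc23)[C@H]2COC(C)(C)O2)[nH]c2ccccc12 | intermediate
19 | colletotryptin C, 2-[2-[(1S,2S)-2,3-dihydroxy-1-(1H-indol-3-yl)propyl]-1H-indol-3-yl]ethyl acetate | CC(=O)OCCc1c([C@H](c2c[nH]c3ccccc23)[C@H](O)CO)[nH]c2ccccc12 | target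

Total step count: 13. Longest linear sequence: 12 (steps 1 to 6 and 8 to 13; step 7 is a one-step side branch).

Steps most likely to fail

Step 3.
- **What may go wrong:** The Lewis-acid-activated oxirane may rearrange by a hydride shift of the Meinwald type, or oligomerise, faster than neutral indole attacks. Partial ionisation at the propargylic carbon would let configuration leak at C1′.
- **Fallback (polarity reversed, known chemistry only):** The indole becomes the substituent of the oxirane and the alkyne becomes the nucleophile. Setting out from indole 5, iodination (I2, KOH, DMF) gives 3-iodo-1H-indole F1, and N-tosylation (NaH, TsCl) gives 3-iodo-1-tosyl-1H-indole F2. Sonogashira coupling with propargyl alcohol gives 3-(1-tosyl-1H-indol-3-yl)prop-2-yn-1-ol F3. Lindlar semihydrogenation (H2, Pd/CaCO3 poisoned with Pb(OAc)2, quinoline) gives (Z)-3-(1-tosyl-1H-indol-3-yl)prop-2-en-1-ol F4. Sharpless asymmetric epoxidation with D-(−)-DIPT gives the cis-oxirane [(2R,3S)-3-(1-tosyl-1H-indol-3-yl)oxiran-2-yl]methanol F5. This is opened at C3 with inversion by diethyl[(trimethylsilyl)ethynyl]aluminium F6 (from trimethylsilylacetylene, n-BuLi and Et2AlCl), the established C3-selective alkynylalane opening of 2,3-epoxy alcohols. The product is (2S,3S)-3-(1-tosyl-1H-indol-3-yl)-5-(trimethylsilyl)pent-4-yne-1,2-diol F7. Acetonide formation under the conditions of step 4 brings the material back to the route at 8.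
- **Why the Z alkene:** Nucleophile and oxirane substituent have exchanged roles, so only the cis-oxirane gives the required C1′/C2′ relationship after inversion.

Step 9.
- **What may go wrong:** The iodoacetate may N-alkylate the anilide anion before palladium intercepts it. Ring closure may occur without transfer of the ester-bearing carbon (protodepalladation or purely base-induced cyclisation). Slow base-induced propargyl–allene isomerisation would erode C1′.
- **Fallback (the two bonds made one after the other):** Setting out from 12, catalytic divalent palladium (PdCl2(MeCN)2) with K2CO3 in MeCN effects aminopalladation–protodepalladation, and the trifluoroacetyl group is lost on aqueous work-up. This gives 2-[(S)-[(4S)-2,2-dimethyl-1,3-dioxolan-4-yl](1-tosyl-1H-indol-3-yl)methyl]-1H-indole F8. Copper-carbenoid C3–H alkylation with ethyl diazoacetate and Cu(OTf)2 in CH2Cl2 is a known functionalisation of 2-substituted N–H indoles. It should take place on the electron-rich indole A rather than on the sulfonyl-deactivated indole B, and it returns to the route at 15.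

Step 2.
- **What may go wrong:** Oxygen transfer to the electron-poor alkene of the enyne may be slow. Less selective background epoxidation could then lower the facial selectivity on which the absolute configuration of the whole route rests, and titanium alkoxides could open the sensitive propargylic oxirane.
- **Fallback (undirected chiral dioxirane instead of hydroxyl-directed titanium peroxide):** Setting out from 3, a Shi epoxidation is used, which is known to epoxidise conjugated E-enynes chemoselectively at the alkene. Conditions are the D-fructose-derived ketone, KHSO5 (as 2KHSO5·KHSO4·K2SO4), K2CO3 buffer, MeCN/dimethoxymethane/H2O, 0 °C. It should give the same (R,R)-oxirane, so the route is rejoined directly at 4. This fallback makes no compound outside the list (F0).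

Further compounds
F1 | step 3 | 3-iodo-1H-indole | Ic1c[nH]c2ccccc12
F2 | step 3 | 3-iodo-1-tosyl-1H-indole | Cc1ccc(cc1)S(=O)(=O)n1cc(I)c2ccccc12
F3 | step 3 | 3-(1-tosyl-1H-indol-3-yl)prop-2-yn-1-ol | OCC#Cc1cn(S(=O)(=O)c2ccc(C)cc2)c2ccccc12
F4 | step 3 | (Z)-3-(1-tosyl-1H-indol-3-yl)prop-2-en-1-ol | OC/C=C\c1cn(S(=O)(=O)c2ccc(C)cc2)c2ccccc12
F5 | step 3 | [(2R,3S)-3-(1-tosyl-1H-indol-3-yl)oxiran-2-yl]methanol | OC[C@H]1O[C@H]1c1cn(S(=O)(=O)c2ccc(C)cc2)c2ccccc12
F6 | step 3 | diethyl[(trimethylsilyl)ethynyl]aluminium | CC[Al](CC)C#C[Si](C)(C)C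
F7 | step 3 | (2S,3S)-3-(1-tosyl-1H-indol-3-yl)-5-(trimethylsilyl)pent-4-yne-1,2-diol | C[Si](C)(C)C#C[C@H](c1cn(S(=O)(=O)c2ccc(C)cc2)c2ccccc12)[C@H](O)CO
F8 | step 9 | 2-[(S)-[(4S)-2,2-dimethyl-1,3-dioxolan-4-yl](1-tosyl-1H-indol-3-yl)methyl]-1H-indole | c1c([C@H](c2cn(S(=O)(=O)c3ccc(C)cc3)c3ccccc23)[C@H]2COC(C)(C)O2)[nH]c2ccccc12
F0 | step 2 | none | none
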